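At early times each substrate molecule meets the coupling partner at its charged level, so I count substrate lifetimes: one lifetime is 1/(k1 × partner level), and N is the number of them that fit into the run.

- dusk: substrate 0.0050 M; coupling partner 11.0 mM; time 15 s
- dawn: substrate 0.0050 M; coupling partner 5.50 mM; time 15 s

    substrate + coupling partner → first product (k1 = 8.8 M⁻¹ s⁻¹)
    coupling partner + first product → double product (k2 = 5.1 M⁻¹ s⁻¹)
    coupling partner + double product → triple product (k3 = 9.6 M⁻¹ s⁻¹)
    coupling partner + double product → over-reaction product (k4 = 36 M⁻¹ s⁻¹)
    2 substrate → self-condensation product (k5 = 0.0092 M⁻¹ s⁻¹)

- in percentages every species weighs as the substrate in it: one self-condensation product counts as two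
- two of one species on the left: rate k times its square, two consumed each time
- run time (dusk): 15 s

* which of these there is most of at the end, counted by the substrate in it, dusk (double product / substrate / over-reaction product / first product)
* which of these there is most of at the end, counted by the substrate in it, dawn (double product / substrate / over-reaction product / first product)
* the largest of these amounts at the end, in percent of the substrate charged, dusk
* the largest of these amounts at the end, in percent of the substrate charged, dawn

With the partner held at its charge, N is 1.45 at dusk and 0.726 at dawn, and exp(−N) leaves 23.5% and 48.4% of the substrate. My first doubt is self-condensation, but at the start at dawn the first step uses substrate 530 times as fast, so I drop it. The second doubt is serious: the partner falls as it reacts, by at least one for each substrate that enters the first step. Taking its level at the middle of that fall, N shrinks to 1.20 at dusk and 0.556 at dawn, which leaves 30.1% and 57.4% of the substrate.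

First product needs no clock of its own. Its making and its loss both carry the partner as a factor, so the partner cancels in their ratio, and each substrate lifetime costs first product s lifetimes, where s is k2/k1, 0.580, the selectivity factor. With a the fraction of substrate left, first product is (a^s − a)/(1 − s) of the charge. That gives 47.0% at dusk and 35.9% at dawn. So in my reckoning there is more first product than substrate at dusk, and more substrate than first product at dawn. One objection stands: first product and double product also consume partner, so my N is still too high and my substrate figures sit low. The gaps of 17 percentage points and 21 points are wide enough that I keep the order.

The forecast names the same leaders, first product at 45% at dusk and substrate at 59% at dawn, saying that “the coupling partner is being depleted”. My own figures are 47.0% and 57.4%.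

The flask gives first product at 46.4% at dusk and substrate at 58.4% at dawn. At dawn, the 58.4% of substrate left and s give 35.2% of first product, and the flask holds 35.2%. Read at 1.0 min, the dawn flask has 34.0% of its substrate and 9.12% of its partner charge left. The same expression gives 46.4% of first product there, and that reading stands at 46.3%.

The constants come from no measurement; the rest is arithmetic.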